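The readings are simulated with made-up constants, noise included.

The easy mistake with these flasks is to read epsilon's clean decay as a rate constant and carry it to every charge.

| setting | delta | beta | epsilon | west | south-east |
|---|---|---|---|---|---|
| substrate | 0.050 M | 0.050 M | 0.034 M | 0.015 M | 0.050 M |
| partner | 0.0475 M | 0.0475 M | 0.0475 M | 0.0475 M | 0.0475 M |
| initiator | 1.7 mM | 3.7 mM | 2.4 mM | 1.2 mM | 2.4 mM |
| remark | run made earlier | run made earlier | run made earlier |  |  |
| time |  |  |  | 8.0 min | 8.0 min |

| run | time / min | target / % | substrate / % |
|---|---|---|---|
| delta | 0.500 | 26 | 78 |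
| delta | 1.33 | 46 | 55 |
| delta | 2.50 | 63 | 38 |
| delta | 4.00 | 71 | 32 |
| delta | 6.00 | 72 | 25 |
| beta | 0.417 | 30 | 72 |
| beta | 0.833 | 45 | 52 |
| beta | 1.50 | 61 | 37 |
| beta | 3.00 | 78 | 24 |
| beta | 6.00 | 79 | 16 |
| epsilon | 0.500 | 38 | 59 |
| epsilon | 1.33 | 72 | 25 |
| epsilon | 2.50 | 94 | 6 |
| epsilon | 4.00 | 100 | 2 |
| epsilon | 6.00 | 98 | 2 |

(readings scatter by 1.5 percentage points)

- the earlier runs were read with a standard deviation of 1.5 percentage points
- a reading or a percentage of target counts all its forms, free or not

- which of the two ends with the higher amount of target, in percent of the substrate charged ("neither" if they lie within 2 percentage points) (west / south-east / neither)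
- target at the end, in percent of the substrate charged, west
- target at the end, in percent of the substrate charged, south-east

Two chemists disagree. The first takes epsilon, where substrate falls to 25% at 1.33 min, and reads a first-order constant of 1.04 min⁻¹. Over 8.0 min that leaves 0.0239% of the substrate, so she expects both flasks to finish and answers "neither".

The second objects that delta, with south-east's substrate, went from 71% to 72% target between 4.00 min and 6.00 min with 25% substrate still present. She reads delta's last target as 0.758 of the partner charge and beta's as 0.832. This is the partner yield, target at the stall per partner charged. A straight line in initiator gives 0.784 at 2.4 mM, a ceiling of 0.0372 M, which is 74.4% of south-east's substrate. Extended beyond the runs to 1.2 mM, the line gives 0.739 and a ceiling of 0.0351 M. That is more than west's 0.015 M of substrate, so in west she lets the first chemist's decay run. Epsilon's 0.034 M also lay below its ceiling, and it read 98% target.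

The forecast sides with the second chemist: west ends higher, with west at 98% (92% to 100%) and south-east at 75% (71% to 80%), on the ground that “something runs out or shuts down”.

The simulation gives 99.4% for west and 76.8% for south-east, so west ends higher.

    initiator → 2 initiating radical (k = 3.90 × 10⁻⁴ s⁻¹)
    substrate + initiating radical → capped initiator + first chain carrier (k = 1.20 × 10⁵ L mol⁻¹ s⁻¹)
    partner + first chain carrier ⇌ target + second chain carrier (K = 1.20, k = 33000 L mol⁻¹ s⁻¹)
    substrate + second chain carrier → by-product + first chain carrier (k = 1.60 × 10⁵ L mol⁻¹ s⁻¹)
    2 first chain carrier → ended chains (k = 7.00 × 10⁶ L mol⁻¹ s⁻¹)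
    crystals ⇌ target, rate k6*(cs6 - [target]) while solid is left; crystals form when [target] > cs6 (solubility = 3.70 mM, k = 0.0180 s⁻¹)
    partner → decomposed reagent (k = 0.00260 s⁻¹)
    target → over-reaction product (k = 1.50 × 10⁻⁶ s⁻¹)

South-east's partner yield comes to 0.809, with 0.173% of partner left, so partner is the limiting reagent there, while 21.5% of substrate remains. The first chemist's finished flask is what west shows, ending with 0% substrate and 19.1% partner. The neighbouring flask is west with 0.037 M of substrate, and west's ceiling is 94.9% of that charge. It gives 94.1% target, a partner yield of 0.733, with 1.2% of partner and 4.8% of substrate left.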